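## Structural features

The target is a heptaphenol in which two 2,3-diaryl-2,3-dihydrobenzofurans are joined by one bond, C3 of the ring A unit to C5' of the ring B unit; ring A also carries an (E)-4-hydroxystyryl group at C4 and a hydroxyl at C6. Ring A is resorcinol-derived (O1 and O6 meta) and ring B is catechol-derived (O1' and the C7' hydroxyl ortho). Each fused dihydrofuran holds two adjacent stereocentres, C2/C3 (2S,3S) and C2'/C3' (2'R,3'R), both trans. The two pairs are insulated from each other by the C3–C5' bond and by ring B, so neither can direct the other; read locally they are mirror images, which calls for two reagent-controlled events of opposite sense. Fragile points are the electron-rich stilbene (acid-induced ring closure onto it, light-induced E/Z isomerisation), the two cyclic 4-oxybenzylic aryl ethers O1–C2 and O1'–C2' (ionisation by Lewis or Brønsted acid) and the seven oxidisable phenols. The real difficulty is absolute control at four carbons in two remote pairs, the crowded C3 lodged between ring B and the 2,6-disubstituted carbon C3a of ring A, and the unmasking of seven phenols at the end. The key step uses the fact that C2' and C3' each bear one ordinary aryl group and that C3' is bonded to C3a', the ring B carbon ortho to the oxygen-bearing C7a'. An (E)-alkenyl boronate standing on C3a' can therefore take up the 4-oxyphenyl group at C2' and the 3,5-dioxyphenyl group at C3' in one catalytic event, leaving boron on C2' as the placeholder for O1'; the same pattern recurs at C2/C3.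

## Logic of the disconnections

32 ⇒ 31. The seven O–H bonds are traced back to O–CH3. One robust mask then covers every oxygen through organolithium, base, peroxide and palladium chemistry, and all aryl building blocks are commercial in this form. The forward step must cleave seven ethers without leaving O1–C2 or O1'–C2' opened and without protonating the stilbene.

31 ⇒ 30. The O1–C2 bond of the ring A dihydrofuran is cut to a phenol and a secondary benzylic alcohol. This turns a ring stereocentre into an open-chain carbinol that can come from a C–B bond. The forward closure has to invert C2 so that the aryl groups end trans.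

30 ⇒ 28 (through 29). C2–O is traced back to C2–B and the phenol to its acetal. The forward sequence must remove the acetal while the carbon still carries boron, because the 4-methoxybenzylic alcohol of 30 would not survive acid, and must then oxidise with retention.

28 ⇒ 26 + 11 + 19. The C3–C5' bond and the C2–aryl bond are cut together. This is the point of highest convergence: two halves of similar size meet and both remaining stereocentres are set by the catalyst, not by the distant ring B centres. The forward step must engage an alkene flanked by two ortho substituents, use the ligand antipode opposite to that of the ring B event and leave the stilbene alone.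

26 ⇒ 24 + 5; 24 ⇒ 23 ⇒ 22 ⇒ 21 ⇒ 20. The alkenyl C–B bond is traced to a terminal alkyne, the alkyne to an aldehyde, the acetal to the phenol, the phenol to the methyl ether ortho to the formyl group, and the formyl C–C bond to an arene C–H. The whole of ring A with its stilbene then comes from one commercial stilbene. The forward steps need regioselective formylation next to the alkene-bearing carbon and selective cleavage of the ortho methoxy group.

19 ⇒ 18 ⇒ 16 (through 17). The triflate S–O bond and then the C5'–O bond are cut back to C5'–Cl. The union needs a triflate, but the handle carried through the ring B event must be inert to palladium there, hence chloride. The forward step must activate an electron-rich aryl chloride without opening or epimerising the dihydrofuran.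

16 ⇒ 15. The O1'–C2' bond is cut, for the same reason and with the same demand (inversion at C2') as in ring A.

15 ⇒ 13 (through 14). C2'–O goes back to C2'–B and the phenol to its acetal, with the same order of events as for 30.

13 ⇒ 7 + 11 + 9. The C2'–aryl and C3'–aryl bonds are cut in one operation. Three simple achiral pieces result and both ring B stereocentres become the outcome of one face selection on an (E)-alkene. The forward step must favour the metallate shift over direct coupling and must not touch the ring chloride.

7 ⇒ 3 + 5; 3 ⇒ 2 ⇒ 1; 5 ⇒ 4; 9 ⇒ 8; 11 ⇒ 10. The alkenyl boronate goes back to a terminal alkyne and a hindered diol, the alkyne to the protected aldehyde and the commercial phenol aldehyde, the diol to a commercial diketone, the triflate to a commercial phenol, and the C–Li bond of the aryl nucleophile to the C–Br bond of a commercial aryl bromide. Each forward step is a standard functional-group operation, and the aryllithium is made once for both couplings.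

## Other disconnections considered

Alternative 1: The cut is the C3–C3a bond of the ring A dihydrofuran, traced back to a flavanone whose C2 comes from (2S)-naringenin. In the forward key step, irradiation of diazo ketone A1 in methanol triggers a Wolff rearrangement. The ring A carbon shifts from the carbonyl carbon to the carbene carbon and the ketene is caught as methyl ester A2, contracting the pyranone to the dihydrofuran.
- In its favour: the C2 configuration is bought, not made, and its spatial arrangement is that of C2 in 32. The C3–C3a bond forms intramolecularly, so the crowding that burdens step 17 does not arise; on this point the alternative is the better plan. The free 4-hydroxyl of A2 is a ready handle for the styryl group, and C3 of A2 can be equilibrated to the trans ester.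
- Against it here: A2 has an ester where 32 has ring B, so the C3–C5' bond must still be made, most plausibly by a decarboxylative radical coupling whose trans selectivity would rest on substrate bias alone. The flavanone C2 centre can open to the chalcone under the basic conditions of diazo transfer. The C2'/C3' pair of ring B gets no help.
- Comparison: structurally it solves one stereo pair from the chiral pool, whereas the chosen plan treats both pairs with one reaction type. Mechanistically the concerted shift is the equal of the metallate shift in reliability at C2 but weaker at C3. In step count it is longer, since protection, diazo transfer, rearrangement, ester removal, arylation and styryl introduction are all needed to reach the stage that 28 reaches in one coupling.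

Alternative 2: The cut removes ring A itself at C7a–C3a, C4–C5 and C6–C7. In the forward key step Cp*RuCl(cod) would join the ynol ether and the enyne of tethered diyne A3 with alkynyl boronate A4 in a (2+2+2) cycloaddition (oxidative cyclisation to a ruthenacycle, alkyne insertion, reductive elimination). This gives A5 and closes ring A and its dihydrofuran together.
- In its favour: the pentasubstituted ring A is created with every substituent in place, the C6 boronate becomes the phenol by oxidation, and the conditions are neutral. Where the chosen plan forces an intermolecular coupling at the hindered C3, this is the better answer to crowding.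
- Against it here: C2 and C3 must already be present in A3, so it is an arene synthesis and not a stereochemical solution; an enantioselective route to A3 would need a reaction such as the one used in the chosen plan. The C3 hydrogen of A3 is benzylic and propargylic and at risk under the basic steps that make the ynol ether, which is itself hydrolytically labile. Boron must end at C6 and not at C5, and the conjugated alkene may take part. In A5 ring B is still an open aryl group, so the ring B dihydrofuran would have to be built afterwards on a molecule that already holds the stilbene.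
- Comparison: structurally it trades the stereo problem for a ring construction. Mechanistically its open question is regiocontrol, where that of the chosen plan is facial control. In step count it is clearly longer. The two plans are equal in the final deprotection problem.

Alternative 3: The cut takes O1'–C2' and C2'–C3' of the ring B dihydrofuran. In the forward key step Cs2CO3 expels sulfinate from sulfone A6 to give the ortho-quinone methide A7. The ylide of sulfonium salt A8 adds to its exocyclic carbon and the phenoxide displaces the sulfide, a (4+1) annulation that gives A9.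
- In its favour: three operations from the bromo analogue of 1 stand against steps 1–9 of the chosen plan, so on step count for ring B the alternative is clearly the better. The trans geometry is inherent in the anti-periplanar closure, equal to the chosen plan. The bromide of A9 is a better handle than the chloride of 16, which costs steps 10 and 11.
- Against it here: the chirality source is stoichiometric. The absolute configuration rests on several events that are not stereospecific: the face of a planar, geometrically mobile quinone methide, the face of the ylide and a possibly reversible betaine formation. A 4-methoxybenzyl ylide is also prone to rearrangement.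
- Comparison: in the chosen plan one catalyst-controlled face selection is followed by three stereospecific events (anti addition, retentive oxidation, invertive closure) and the chirality source is catalytic. This predictability, and the fact that the same reaction can be repeated at C2/C3 where a quinone methide would be flanked by two ortho substituents, is why the longer route is preferred. The annulation is kept as the fallback for step 7.

Key step: step 7

Remark (boron ligand): β-substituted alkenyl pinacol boronates tend to undergo direct Suzuki coupling in this reaction, so the pinacol ester is replaced by the more hindered ester of cis-1,2-dimethylacenaphthene-1,2-diol, written B(mac) (boron in a 6b,9a-dimethyl-6b,9a-dihydroacenaphtho[1,2-d][1,3,2]dioxaborol-8-yl group); the carbon skeletons of precursor and product are unchanged.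

Remark (ligand): MandyPhos is 1,1'-bis[bis(4-methoxy-3,5-dimethylphenyl)phosphino]-2,2'-bis[(dimethylamino)(phenyl)methyl]ferrocene. Its (Rp,Rp) antipode is assumed to deliver the (1S,2R) series; if the sense is the opposite, the two antipodes are exchanged between steps 7 and 17 and nothing else changes.

Remark (configuration): the (1S,2R) boronate 13 is the anti adduct of the (E)-alkene; retentive oxidation and invertive closure convert it into (2R,3R)-16.

Remark (aryl nucleophile): 4-methoxyphenyllithium 11 is assumed to be prepared once as a titrated ethereal solution, kept cold under argon and drawn on for both couplings.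

## Route

Step 1
Reactants: 1 5-chloro-2-hydroxy-3-methoxybenzaldehyde
Product: 2 5-chloro-3-methoxy-2-(methoxymethoxy)benzaldehyde
Conditions: MOMCl, i-Pr2NEt, CH2Cl2, 0 → 25 °C
Reagents that add atoms: chloromethyl methyl ether, COCCl
Why: O-alkylation of the phenol to its methoxymethyl acetal; the acetal withstands aryllithium, base and palladium and can later be removed by acid while the C–B bond is still in place.

Step 2
Reactants: 2 5-chloro-3-methoxy-2-(methoxymethoxy)benzaldehyde
Product: 3 5-chloro-1-ethynyl-3-methoxy-2-(methoxymethoxy)benzene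
Conditions: dimethyl (1-diazo-2-oxopropyl)phosphonate, K2CO3, MeOH, 0 → 25 °C
Reagents that add atoms: dimethyl (1-diazo-2-oxopropyl)phosphonate, CC(=O)C(=[N+]=[N-])P(=O)(OC)OC
Why: Seyferth–Gilbert homologation in the Ohira–Bestmann variant: the diazomethylphosphonate anion formed by methanolysis adds to the aldehyde, phosphate is eliminated and loss of N2 with a 1,2-shift gives the terminal alkyne; the carbonate base spares the aryl chloride and the acetal.

Step 3
Reactants: 4 acenaphthylene-1,2-dione
Product: 5 cis-1,2-dimethyl-1,2-dihydroacenaphthylene-1,2-diol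
Conditions: AlMe3 (2.5 equiv), toluene, 0 → 25 °C; aq. HCl; recrystallisation
Reagents that add atoms: trimethylaluminium, C[Al](C)C
Why: Double 1,2-addition of a methylaluminium reagent to the 1,2-diketone; the second methyl group is expected to enter anti to the aluminium alkoxide formed first, which puts both methyl groups on one face, and the cis (meso) diol is purified by crystallisation and is the only isomer able to form the five-membered boronate.

Step 4
Reactants: 3 5-chloro-1-ethynyl-3-methoxy-2-(methoxymethoxy)benzene; 5 cis-1,2-dimethyl-1,2-dihydroacenaphthylene-1,2-diol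
Product: 7 (E)-2-[5-chloro-3-methoxy-2-(methoxymethoxy)phenyl]ethenyl B(mac) boronate, via catechol boronate 6 (not isolated)
Conditions: catecholborane, Cy2BH (10 mol%), THF, 25 °C; then 5, THF, 25 °C
Reagents that add atoms: catecholborane, B1Oc2ccccc2O1
Why: Dialkylborane-catalysed hydroboration of the terminal alkyne: syn, anti-Markovnikov addition of B–H places boron on the terminal carbon and fixes the (E)-geometry; transesterification with the more basic aliphatic diol 5 then releases catechol and installs the hindered ligand.

Step 5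
Reactants: 8 3,5-dimethoxyphenol
Product: 9 3,5-dimethoxyphenyl trifluoromethanesulfonate
Conditions: Tf2O, pyridine, CH2Cl2, 0 °C
Reagents that add atoms: trifluoromethanesulfonic anhydride, O=S(=O)(OS(=O)(=O)C(F)(F)F)C(F)(F)F
Why: O-sulfonylation of the phenol gives the aryl electrophile for oxidative addition; no other nucleophilic site is present.

Step 6
Reactants: 10 4-bromoanisole
Product: 11 4-methoxyphenyllithium (obtained and kept as a titrated solution in Et2O)
Conditions: t-BuLi (2.0 equiv), Et2O, −78 → 0 °C; titration; storage at −20 °C under Ar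
Reagents that add atoms: tert-butyllithium, [Li]C(C)(C)C
Why: Bromine–lithium exchange: the first equivalent of t-BuLi exchanges with the aryl bromide and the second destroys the tert-butyl bromide formed, giving 2-methylpropane, 2-methylpropene and LiBr, so the aryllithium cannot be alkylated. The para methoxy group does not direct a competing lithiation at this temperature, and the ethereal solution is stable enough in the cold to serve both steps 7 and 17 after re-titration.

Step 7
Reactants: 7 (E)-2-[5-chloro-3-methoxy-2-(methoxymethoxy)phenyl]ethenyl B(mac) boronate; 11 4-methoxyphenyllithium; 9 3,5-dimethoxyphenyl trifluoromethanesulfonate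
Product: 13 (1S,2R)-2-[5-chloro-3-methoxy-2-(methoxymethoxy)phenyl]-2-(3,5-dimethoxyphenyl)-1-(4-methoxyphenyl)ethyl B(mac) boronate, via lithium alkenyl(aryl)borate 12 (not isolated)
Conditions: 11 (1.0 equiv, Et2O solution), 7, THF, −78 → 25 °C; then 9, Pd(OAc)2 (3 mol%), (Rp,Rp)-MandyPhos (3.6 mol%), NaOTf, THF, 60 °C
Reagents that add atoms: none
Why: Enantioselective conjunctive cross-coupling, a palladium-induced 1,2-metallate rearrangement known for alkenylboron ate complexes and aryl triflates and, with this boron ligand class, for β-substituted alkenes. The aryllithium 11 adds to boron of 7 to form 12; Pd(OAc)2 is reduced to zerovalent palladium, which inserts into the C–O bond of 9, and the cationic aryl divalent palladium binds the alkene of 12 and induces migration of the 4-methoxyphenyl group from boron to C2' anti to the metal; reductive elimination from the C3'-bound palladium then joins C3' to the 3,5-dimethoxyphenyl group with retention. No ring is closed. C3' is set by the alkene face that the ligand-bound palladium selects; C2' follows from it because the shift is anti-periplanar and the alkene is (E), so the two aryl groups add anti and the relative configuration is a matter of geometry, not of a second selection. The step needs the metallate shift to outrun direct transfer of a group from boron to palladium, which the bulky electron-rich diolate on boron secures; it needs the triflate to react in preference to the ring chloride, which holds because that chloride is para to an alkoxy group and inert to this catalyst at 60 °C. NaOTf removes the bromide carried in with the solution of 11, which would otherwise occupy the cationic palladium.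

Step 8
Reactants: 13 (1S,2R)-2-[5-chloro-3-methoxy-2-(methoxymethoxy)phenyl]-2-(3,5-dimethoxyphenyl)-1-(4-methoxyphenyl)ethyl B(mac) boronate
Product: 15 4-chloro-2-[(1R,2S)-1-(3,5-dimethoxyphenyl)-2-hydroxy-2-(4-methoxyphenyl)ethyl]-6-methoxyphenol, via phenol boronate 14 (not isolated)
Conditions: HCl (1 M), MeOH/THF, 40 °C; then NaOH (aq), H2O2 (30%), THF, 0 → 25 °C
Reagents that add atoms: hydrogen peroxide, OO
Why: Acid-catalysed methanolysis of the acetal followed by boronate oxidation, in which carbon migrates from boron to oxygen with retention; the acid is used while C2' still carries boron, so the acid-labile 4-methoxybenzylic alcohol is formed only under base.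

Step 9
Reactants: 15 4-chloro-2-[(1R,2S)-1-(3,5-dimethoxyphenyl)-2-hydroxy-2-(4-methoxyphenyl)ethyl]-6-methoxyphenol
Product: 16 (2R,3R)-5-chloro-3-(3,5-dimethoxyphenyl)-7-methoxy-2-(4-methoxyphenyl)-2,3-dihydro-1-benzofuran
Conditions: PPh3, DIAD, THF, 0 → 25 °C
Reagents that add atoms: none
Why: Intramolecular Mitsunobu etherification: the phenoxide displaces the oxyphosphonium group in a 5-exo-tet SN2 closure, inverting C2' and placing the two aryl groups trans; an ionising pathway would also favour the trans ring, so both pathways converge.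

Step 10
Reactants: 16 (2R,3R)-5-chloro-3-(3,5-dimethoxyphenyl)-7-methoxy-2-(4-methoxyphenyl)-2,3-dihydro-1-benzofuran
Product: 18 (2R,3R)-3-(3,5-dimethoxyphenyl)-7-methoxy-2-(4-methoxyphenyl)-2,3-dihydro-1-benzofuran-5-ol, via pinacol boronate 17 (not isolated)
Conditions: B2pin2, Pd2(dba)3 (2 mol%), XPhos (8 mol%), KOAc, 1,4-dioxane, 100 °C; then H2O2 (30%), NaOH (aq), THF, 0 °C
Reagents that add atoms: bis(pinacolato)diboron, CC1(C)OB(OC1(C)C)B1OC(C)(C)C(C)(C)O1 (boron and pinacol of 17 only); hydrogen peroxide, OO (phenol oxygen of 18)
Why: Miyaura borylation, in which the bulky electron-rich biarylphosphine lets zerovalent palladium insert into the electron-rich C5'–Cl bond, followed by oxidation of the aryl boronate with aryl migration to oxygen; the weak base in the hot stage and the cold, brief peroxide stage spare the doubly benzylic C3' hydrogen and the cyclic ether.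

Step 11
Reactants: 18 (2R,3R)-3-(3,5-dimethoxyphenyl)-7-methoxy-2-(4-methoxyphenyl)-2,3-dihydro-1-benzofuran-5-ol
Product: 19 (2R,3R)-3-(3,5-dimethoxyphenyl)-7-methoxy-2-(4-methoxyphenyl)-2,3-dihydro-1-benzofuran-5-yl trifluoromethanesulfonate
Conditions: Tf2O, pyridine, CH2Cl2, 0 °C
Reagents that add atoms: trifluoromethanesulfonic anhydride, O=S(=O)(OS(=O)(=O)C(F)(F)F)C(F)(F)F
Why: O-sulfonylation of the only free hydroxyl gives the unhindered C5' electrophile needed for the union.

Step 12
Reactants: 20 (E)-3,4',5-trimethoxystilbene
Product: 21 2,4-dimethoxy-6-[(E)-2-(4-methoxyphenyl)ethenyl]benzaldehyde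
Conditions: POCl3, DMF, 0 → 60 °C; aq. NaOAc
Reagents that add atoms: N,N-dimethylformamide, CN(C)C=O; water, O
Why: Vilsmeier–Haack formylation: the chloroiminium ion attacks the dimethoxy ring at the position para to one methoxy group and ortho to the other, next to the alkene-bearing carbon, the most activated and least hindered site; hydrolysis of the iminium gives the aldehyde.

Step 13
Reactants: 21 2,4-dimethoxy-6-[(E)-2-(4-methoxyphenyl)ethenyl]benzaldehyde
Product: 22 2-hydroxy-4-methoxy-6-[(E)-2-(4-methoxyphenyl)ethenyl]benzaldehyde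
Conditions: BCl3 (1.2 equiv), CH2Cl2, −78 → 0 °C; H2O
Reagents that add atoms: none
Why: Chelation-directed Lewis acid ether cleavage: boron bound to the aldehyde oxygen activates only the ortho methoxy group, whose methyl is taken by chloride; the limited amount of reagent and the low temperature spare the other ethers and the stilbene.

Step 14
Reactants: 22 2-hydroxy-4-methoxy-6-[(E)-2-(4-methoxyphenyl)ethenyl]benzaldehyde
Product: 23 4-methoxy-2-(methoxymethoxy)-6-[(E)-2-(4-methoxyphenyl)ethenyl]benzaldehyde
Conditions: MOMCl, i-Pr2NEt, CH2Cl2, 0 → 40 °C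
Reagents that add atoms: chloromethyl methyl ether, COCCl
Why: O-alkylation of the hydrogen-bonded phenol to its methoxymethyl acetal, the same temporary mask as in ring B and distinct from the six methyl ethers.

Step 15
Reactants: 23 4-methoxy-2-(methoxymethoxy)-6-[(E)-2-(4-methoxyphenyl)ethenyl]benzaldehyde
Product: 24 2-ethynyl-5-methoxy-1-(methoxymethoxy)-3-[(E)-2-(4-methoxyphenyl)ethenyl]benzene
Conditions: dimethyl (1-diazo-2-oxopropyl)phosphonate, K2CO3, MeOH/THF, 25 °C
Reagents that add atoms: dimethyl (1-diazo-2-oxopropyl)phosphonate, CC(=O)C(=[N+]=[N-])P(=O)(OC)OC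
Why: Ohira–Bestmann alkynylation as in step 2; the small diazomethylphosphonate anion reaches the 2,6-disubstituted aldehyde and the stilbene is inert to it.

Step 16
Reactants: 24 2-ethynyl-5-methoxy-1-(methoxymethoxy)-3-[(E)-2-(4-methoxyphenyl)ethenyl]benzene; 5 cis-1,2-dimethyl-1,2-dihydroacenaphthylene-1,2-diol
Product: 26 (E)-2-[4-methoxy-2-(methoxymethoxy)-6-[(E)-2-(4-methoxyphenyl)ethenyl]phenyl]ethenyl B(mac) boronate, via catechol boronate 25 (not isolated)
Conditions: catecholborane, Cy2BH (10 mol%), THF, 25 °C; then 5, THF, 25 °C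
Reagents that add atoms: catecholborane, B1Oc2ccccc2O1
Why: Catalysed syn hydroboration of the terminal alkyne and transesterification as in step 4; the terminal alkyne reacts far faster than the 1,2-diaryl alkene, so the stilbene stays untouched.

Step 17
Reactants: 26 (E)-2-[4-methoxy-2-(methoxymethoxy)-6-[(E)-2-(4-methoxyphenyl)ethenyl]phenyl]ethenyl B(mac) boronate; 11 4-methoxyphenyllithium; 19 (2R,3R)-3-(3,5-dimethoxyphenyl)-7-methoxy-2-(4-methoxyphenyl)-2,3-dihydro-1-benzofuran-5-yl trifluoromethanesulfonate
Product: 28 (1R,2S)-2-[(2R,3R)-3-(3,5-dimethoxyphenyl)-7-methoxy-2-(4-methoxyphenyl)-2,3-dihydro-1-benzofuran-5-yl]-2-[4-methoxy-2-(methoxymethoxy)-6-[(E)-2-(4-methoxyphenyl)ethenyl]phenyl]-1-(4-methoxyphenyl)ethyl B(mac) boronate, via lithium alkenyl(aryl)borate 27 (not isolated)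
Conditions: 11 (1.0 equiv, Et2O solution), 26, THF, −78 → 25 °C; then 19, Pd(OAc)2 (5 mol%), (Sp,Sp)-MandyPhos (6 mol%), NaOTf, THF, 60 °C
Reagents that add atoms: none
Why: Second conjunctive cross-coupling by the mechanism of step 7: the mirror-image ligand selects the opposite alkene face, so C3 and C2 arise under reagent control whatever the remote ring B centres, and anti addition across the (E)-alkene again fixes their relative configuration. The C5' triflate is unhindered, and the stilbene carries no boron and is therefore not activated for the metallate shift.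

Step 18
Reactants: 28 (1R,2S)-alkyl B(mac) boronate bearing the ring B unit on C2 and the acetal-protected ring A aryl group
Product: 30 (1R,2S)-2-[(2R,3R)-3-(3,5-dimethoxyphenyl)-7-methoxy-2-(4-methoxyphenyl)-2,3-dihydro-1-benzofuran-5-yl]-2-[2-hydroxy-4-methoxy-6-[(E)-2-(4-methoxyphenyl)ethenyl]phenyl]-1-(4-methoxyphenyl)ethan-1-ol, via phenol boronate 29 (not isolated)
Conditions: HCl (0.5 M), MeOH/THF, 25 → 40 °C; then NaOH (aq), H2O2 (30%), THF, 0 → 25 °C
Reagents that add atoms: hydrogen peroxide, OO
Why: Acetal methanolysis then boronate oxidation with retention, in the same order as step 8; the dilute acid cleaves the acetal much faster than the cyclic benzylic ether of ring B, and alkaline peroxide does not epoxidise an electron-rich stilbene.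

Step 19
Reactants: 30 (1R,2S)-phenol alcohol of the ring A unit
Product: 31 (2S,3S)-3-[(2R,3R)-3-(3,5-dimethoxyphenyl)-7-methoxy-2-(4-methoxyphenyl)-2,3-dihydro-1-benzofuran-5-yl]-6-methoxy-2-(4-methoxyphenyl)-4-[(E)-2-(4-methoxyphenyl)ethenyl]-2,3-dihydro-1-benzofuran
Conditions: PPh3, DIAD, THF, 0 → 25 °C
Reagents that add atoms: none
Why: Intramolecular Mitsunobu etherification as in step 9: 5-exo-tet displacement by the ring A phenoxide inverts C2 and gives the trans ring, with an ionising pathway leading to the same trans isomer.

Step 20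
Reactants: 31 heptamethyl ether of the target
Product: 32 (2S,3S)-3-[(2R,3R)-3-(3,5-dihydroxyphenyl)-7-hydroxy-2-(4-hydroxyphenyl)-2,3-dihydro-1-benzofuran-5-yl]-2-(4-hydroxyphenyl)-4-[(E)-2-(4-hydroxyphenyl)ethenyl]-2,3-dihydro-1-benzofuran-6-ol
Conditions: BBr3 (12 equiv), CH2Cl2, −78 → 0 °C, dark; MeOH then aq. NaHCO3 at −78 °C
Reagents that add atoms: none
Why: Lewis acid cleavage of aryl methyl ethers: each ether oxygen binds boron and bromide removes the methyl group by SN2. No proton source is present until the cold buffered quench, and a dihydrofuran that opens can only re-close to the trans ring because C3 and C3' are untouched.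

## Compound list

1 | 5-chloro-2-hydroxy-3-methoxybenzaldehyde | COc1cc(Cl)cc(C=O)c1O | starting material
2 | 5-chloro-3-methoxy-2-(methoxymethoxy)benzaldehyde | COCOc1c(OC)cc(Cl)cc1C=O | intermediate
3 | 5-chloro-1-ethynyl-3-methoxy-2-(methoxymethoxy)benzene | COCOc1c(OC)cc(Cl)cc1C#C | intermediate
4 | acenaphthylene-1,2-dione | O=C1C(=O)c2cccc3cccc1c23 | starting material
5 | cis-1,2-dimethyl-1,2-dihydroacenaphthylene-1,2-diol (meso) | C[C@@]1(O)c2cccc3cccc(c23)[C@]1(C)O | intermediate
6 | 2-[(E)-2-[5-chloro-3-methoxy-2-(methoxymethoxy)phenyl]ethenyl]-1,3,2-benzodioxaborole | COCOc1c(OC)cc(Cl)cc1/C=C/B1Oc2ccccc2O1 | intermediate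
7 | 8-[(E)-2-[5-chloro-3-methoxy-2-(methoxymethoxy)phenyl]ethenyl]-6b,9a-dimethyl-6b,9a-dihydroacenaphtho[1,2-d][1,3,2]dioxaborole (cis ring fusion) | COCOc1c(OC)cc(Cl)cc1/C=C/B1O[C@]2(C)c3cccc4cccc(c34)[C@]2(C)O1 | intermediate
8 | 3,5-dimethoxyphenol | COc1cc(O)cc(OC)c1 | starting material
9 | 3,5-dimethoxyphenyl trifluoromethanesulfonate | COc1cc(OC)cc(OS(=O)(=O)C(F)(F)F)c1 | intermediate
10 | 4-bromoanisole | COc1ccc(Br)cc1 | starting material
11 | 4-methoxyphenyllithium | [Li]c1ccc(OC)cc1 | intermediate
12 | lithium borate from 7 and 11 (boron bearing the (E)-alkenyl group, the 4-methoxyphenyl group and the mac diolate; configuration at boron not defined) | [Li+].COCOc1c(OC)cc(Cl)cc1/C=C/[B-]1(c2ccc(OC)cc2)O[C@]2(C)c3cccc4cccc(c34)[C@]2(C)O1 | intermediate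
13 | (1S,2R)-2-[5-chloro-3-methoxy-2-(methoxymethoxy)phenyl]-2-(3,5-dimethoxyphenyl)-1-(4-methoxyphenyl)ethyl B(mac) boronate | COCOc1c(OC)cc(Cl)cc1[C@@H](c1cc(OC)cc(OC)c1)[C@@H](c1ccc(OC)cc1)B1O[C@]2(C)c3cccc4cccc(c34)[C@]2(C)O1 | intermediate
14 | 4-chloro-2-[(1R,2S)-1-(3,5-dimethoxyphenyl)-2-(4-methoxyphenyl)-2-B(mac)-ethyl]-6-methoxyphenol | Oc1c(OC)cc(Cl)cc1[C@@H](c1cc(OC)cc(OC)c1)[C@@H](c1ccc(OC)cc1)B1O[C@]2(C)c3cccc4cccc(c34)[C@]2(C)O1 | intermediate
15 | 4-chloro-2-[(1R,2S)-1-(3,5-dimethoxyphenyl)-2-hydroxy-2-(4-methoxyphenyl)ethyl]-6-methoxyphenol | Oc1c(OC)cc(Cl)cc1[C@@H](c1cc(OC)cc(OC)c1)[C@@H](c1ccc(OC)cc1)O | intermediate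
16 | (2R,3R)-5-chloro-3-(3,5-dimethoxyphenyl)-7-methoxy-2-(4-methoxyphenyl)-2,3-dihydro-1-benzofuran | Clc1cc(OC)c2c(c1)[C@@H](c1cc(OC)cc(OC)c1)[C@H](c1ccc(OC)cc1)O2 | intermediate
17 | 2-[(2R,3R)-3-(3,5-dimethoxyphenyl)-7-methoxy-2-(4-methoxyphenyl)-2,3-dihydro-1-benzofuran-5-yl]-4,4,5,5-tetramethyl-1,3,2-dioxaborolane | CC1(C)OB(OC1(C)C)c1cc(OC)c2c(c1)[C@@H](c1cc(OC)cc(OC)c1)[C@H](c1ccc(OC)cc1)O2 | intermediate
18 | (2R,3R)-3-(3,5-dimethoxyphenyl)-7-methoxy-2-(4-methoxyphenyl)-2,3-dihydro-1-benzofuran-5-ol | Oc1cc(OC)c2c(c1)[C@@H](c1cc(OC)cc(OC)c1)[C@H](c1ccc(OC)cc1)O2 | intermediate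
19 | (2R,3R)-3-(3,5-dimethoxyphenyl)-7-methoxy-2-(4-methoxyphenyl)-2,3-dihydro-1-benzofuran-5-yl trifluoromethanesulfonate | FC(F)(F)S(=O)(=O)Oc1cc(OC)c2c(c1)[C@@H](c1cc(OC)cc(OC)c1)[C@H](c1ccc(OC)cc1)O2 | intermediate
20 | (E)-3,4',5-trimethoxystilbene | COc1ccc(/C=C/c2cc(OC)cc(OC)c2)cc1 | starting material
21 | 2,4-dimethoxy-6-[(E)-2-(4-methoxyphenyl)ethenyl]benzaldehyde | COc1ccc(/C=C/c2cc(OC)cc(OC)c2C=O)cc1 | intermediate
22 | 2-hydroxy-4-methoxy-6-[(E)-2-(4-methoxyphenyl)ethenyl]benzaldehyde | COc1ccc(/C=C/c2cc(OC)cc(O)c2C=O)cc1 | intermediate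
23 | 4-methoxy-2-(methoxymethoxy)-6-[(E)-2-(4-methoxyphenyl)ethenyl]benzaldehyde | COCOc1cc(OC)cc(/C=C/c2ccc(OC)cc2)c1C=O | intermediate
24 | 2-ethynyl-5-methoxy-1-(methoxymethoxy)-3-[(E)-2-(4-methoxyphenyl)ethenyl]benzene | COCOc1cc(OC)cc(/C=C/c2ccc(OC)cc2)c1C#C | intermediate
25 | 2-[(E)-2-[4-methoxy-2-(methoxymethoxy)-6-[(E)-2-(4-methoxyphenyl)ethenyl]phenyl]ethenyl]-1,3,2-benzodioxaborole | COCOc1cc(OC)cc(/C=C/c2ccc(OC)cc2)c1/C=C/B1Oc2ccccc2O1 | intermediate
26 | (E)-2-[4-methoxy-2-(methoxymethoxy)-6-[(E)-2-(4-methoxyphenyl)ethenyl]phenyl]ethenyl B(mac) boronate | COCOc1cc(OC)cc(/C=C/c2ccc(OC)cc2)c1/C=C/B1O[C@]2(C)c3cccc4cccc(c34)[C@]2(C)O1 | intermediate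
27 | lithium borate from 26 and 11 (boron bearing the (E)-alkenyl group, the 4-methoxyphenyl group and the mac diolate; configuration at boron not defined) | [Li+].COCOc1cc(OC)cc(/C=C/c2ccc(OC)cc2)c1/C=C/[B-]1(c2ccc(OC)cc2)O[C@]2(C)c3cccc4cccc(c34)[C@]2(C)O1 | intermediate
28 | (1R,2S)-2-[(2R,3R)-3-(3,5-dimethoxyphenyl)-7-methoxy-2-(4-methoxyphenyl)-2,3-dihydro-1-benzofuran-5-yl]-2-[4-methoxy-2-(methoxymethoxy)-6-[(E)-2-(4-methoxyphenyl)ethenyl]phenyl]-1-(4-methoxyphenyl)ethyl B(mac) boronate | COCOc1cc(OC)cc(/C=C/c2ccc(OC)cc2)c1[C@H](c1cc(OC)c2c(c1)[C@@H](c1cc(OC)cc(OC)c1)[C@H](c1ccc(OC)cc1)O2)[C@H](c1ccc(OC)cc1)B1O[C@]2(C)c3cccc4cccc(c34)[C@]2(C)O1 | intermediate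
29 | phenol corresponding to 28 (2-hydroxy in place of 2-methoxymethoxy on the ring A aryl group, same (1R,2S) and (2R,3R) centres) | Oc1cc(OC)cc(/C=C/c2ccc(OC)cc2)c1[C@H](c1cc(OC)c2c(c1)[C@@H](c1cc(OC)cc(OC)c1)[C@H](c1ccc(OC)cc1)O2)[C@H](c1ccc(OC)cc1)B1O[C@]2(C)c3cccc4cccc(c34)[C@]2(C)O1 | intermediate
30 | (1R,2S)-2-[(2R,3R)-3-(3,5-dimethoxyphenyl)-7-methoxy-2-(4-methoxyphenyl)-2,3-dihydro-1-benzofuran-5-yl]-2-[2-hydroxy-4-methoxy-6-[(E)-2-(4-methoxyphenyl)ethenyl]phenyl]-1-(4-methoxyphenyl)ethan-1-ol | Oc1cc(OC)cc(/C=C/c2ccc(OC)cc2)c1[C@H](c1cc(OC)c2c(c1)[C@@H](c1cc(OC)cc(OC)c1)[C@H](c1ccc(OC)cc1)O2)[C@H](c1ccc(OC)cc1)O | intermediate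
31 | (2S,3S)-3-[(2R,3R)-3-(3,5-dimethoxyphenyl)-7-methoxy-2-(4-methoxyphenyl)-2,3-dihydro-1-benzofuran-5-yl]-6-methoxy-2-(4-methoxyphenyl)-4-[(E)-2-(4-methoxyphenyl)ethenyl]-2,3-dihydro-1-benzofuran | COc1ccc(/C=C/c2cc(OC)cc3c2[C@H](c2cc(OC)c4c(c2)[C@@H](c2cc(OC)cc(OC)c2)[C@H](c2ccc(OC)cc2)O4)[C@@H](c2ccc(OC)cc2)O3)cc1 | intermediate
32 | (2S,3S)-3-[(2R,3R)-3-(3,5-dihydroxyphenyl)-7-hydroxy-2-(4-hydroxyphenyl)-2,3-dihydro-1-benzofuran-5-yl]-2-(4-hydroxyphenyl)-4-[(E)-2-(4-hydroxyphenyl)ethenyl]-2,3-dihydro-1-benzofuran-6-ol | Oc1ccc(/C=C/c2cc(O)cc3c2[C@H](c2cc(O)c4c(c2)[C@@H](c2cc(O)cc(O)c2)[C@H](c2ccc(O)cc2)O4)[C@@H](c2ccc(O)cc2)O3)cc1 | target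

## Step count and least certain steps

Total step count: 20. Longest linear sequence: 12 steps (1, 2, 4, 7, 8, 9, 10, 11, 17, 18, 19, 20); the ring A branch (steps 12–16) and the reagent steps 3, 5 and 6 are convergent.

Step 7 (key step). What may go wrong: direct transfer of an organic group from boron to palladium (Suzuki coupling) may outrun the metallate shift, because the β-carbon carries an ortho-substituted aryl group; facial selectivity at that crowded alkene may also be poor. Fallback, setting out from 1 and returning at 16: 1 is treated with two equivalents of 3,5-dimethoxyphenylmagnesium bromide to give the ortho-hydroxybenzhydrol F1. Acid-mediated exchange of its hydroxyl for sulfinate with sodium 4-methylbenzenesulfinate gives the sulfone F2. Cs2CO3 then releases the ortho-quinone methide, which is intercepted by the ylide of the C2-symmetric sulfonium salt F3 (from (2R,5R)-2,5-dimethylthiolane and 4-methoxybenzyl bromide, the thiolane antipode being matched to the (2R,3R) series) in a (4+1) annulation that gives 16 in place of steps 1, 2, 4, 5 and 7–9, while steps 3 and 6 remain in use for the ring A half.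

Step 17. What may go wrong: palladium may coordinate only slowly to the alkene of 27, which is twisted out of conjugation and shielded by two ortho substituents, so that direct coupling or arylation of the stilbene takes over. Fallback, setting out from 16 and returning at 31: 16 is borylated as in step 10 and the pinacol boronate 17 is isolated. Addition of 17 to aldehyde 23 with [RhCl(cod)]2 and KOH in aqueous dioxane gives the diaryl carbinol F4 as both epimers at the carbinol carbon. Sodium 4-methylbenzenesulfinate and HCl in MeOH/THF remove the acetal and exchange hydroxyl for sulfinate, giving the sulfone F5. Cs2CO3 and the antipodal sulfonium salt F6 then close the ring A dihydrofuran by the same (4+1) annulation under reagent control, giving 31 and bypassing steps 11 and 15–19.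

Step 20. What may go wrong: the Lewis acid may ionise O1–C2, or HBr formed at the quench may protonate the stilbene, and the cation may then be captured by the stilbene or by C4'/C6' of ring B, so that a new ring forms instead of simple deprotection. Fallback, setting out from 31 and returning at 32: the stilbene is excised before the Lewis acid is used and rebuilt afterwards. Cleavage of 31 with OsO4/NaIO4 gives the C4 aldehyde F7; BBr3 then meets no alkene and gives the hexaphenol aldehyde F8, in which an opened dihydrofuran can only re-close to the trans ring. Silylation with t-BuMe2SiCl and imidazole gives the hexakis-silyl ether F9. Horner–Wadsworth–Emmons olefination with the silylated phosphonate F10 (from diethyl (4-hydroxybenzyl)phosphonate and t-BuMe2SiCl) and NaH gives the heptakis-silyl ether F11 with the (E)-alkene. Bu4NF buffered with AcOH then releases 32 under neutral conditions.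

Step 8. What may go wrong: boron may be lost by protodeboronation or solvolysis of the boronate during the acidic acetal cleavage, or oxidation of the hindered boronate may stall. Fallback, setting out from 13 and returning at 16: 13 is oxidised first with NaOH and H2O2 to the acetal-protected alcohol F12, which is then treated with TsOH in MeOH/CH2Cl2. Loss of the acetal and ionisation of the 4-methoxybenzylic alcohol occur together, and the phenol captures the cation on the face away from the C3' aryl group. This SN1 closure, in which C3' controls C2', gives the trans ring of 16 directly and bypasses step 9.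

## Further compounds

F1 | step 7 | 4-chloro-2-[(3,5-dimethoxyphenyl)(hydroxy)methyl]-6-methoxyphenol (racemic) | COc1cc(Cl)cc(C(O)c2cc(OC)cc(OC)c2)c1O
F2 | step 7 | 4-chloro-2-[(3,5-dimethoxyphenyl)(4-methylbenzenesulfonyl)methyl]-6-methoxyphenol (racemic) | COc1cc(Cl)cc(C(c2cc(OC)cc(OC)c2)S(=O)(=O)c2ccc(C)cc2)c1O
F3 | step 7 | (2R,5R)-1-(4-methoxybenzyl)-2,5-dimethylthiolan-1-ium bromide | C[C@@H]1CC[C@@H](C)[S+]1Cc1ccc(OC)cc1.[Br-]
F4 | step 17 | [(2R,3R)-3-(3,5-dimethoxyphenyl)-7-methoxy-2-(4-methoxyphenyl)-2,3-dihydro-1-benzofuran-5-yl][4-methoxy-2-(methoxymethoxy)-6-[(E)-2-(4-methoxyphenyl)ethenyl]phenyl]methanol (both carbinol epimers) | COCOc1cc(OC)cc(/C=C/c2ccc(OC)cc2)c1C(O)c1cc(OC)c2c(c1)[C@@H](c1cc(OC)cc(OC)c1)[C@H](c1ccc(OC)cc1)O2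
F5 | step 17 | 2-[[(2R,3R)-3-(3,5-dimethoxyphenyl)-7-methoxy-2-(4-methoxyphenyl)-2,3-dihydro-1-benzofuran-5-yl](4-methylbenzenesulfonyl)methyl]-5-methoxy-3-[(E)-2-(4-methoxyphenyl)ethenyl]phenol (both epimers at the sulfonyl carbon) | Oc1cc(OC)cc(/C=C/c2ccc(OC)cc2)c1C(c1cc(OC)c2c(c1)[C@@H](c1cc(OC)cc(OC)c1)[C@H](c1ccc(OC)cc1)O2)S(=O)(=O)c1ccc(C)cc1
F6 | step 17 | (2S,5S)-1-(4-methoxybenzyl)-2,5-dimethylthiolan-1-ium bromide | C[C@H]1CC[C@H](C)[S+]1Cc1ccc(OC)cc1.[Br-]
F7 | step 20 | (2S,3S)-3-[(2R,3R)-3-(3,5-dimethoxyphenyl)-7-methoxy-2-(4-methoxyphenyl)-2,3-dihydro-1-benzofuran-5-yl]-6-methoxy-2-(4-methoxyphenyl)-2,3-dihydro-1-benzofuran-4-carbaldehyde | O=Cc1cc(OC)cc2c1[C@H](c1cc(OC)c3c(c1)[C@@H](c1cc(OC)cc(OC)c1)[C@H](c1ccc(OC)cc1)O3)[C@@H](c1ccc(OC)cc1)O2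
F8 | step 20 | (2S,3S)-3-[(2R,3R)-3-(3,5-dihydroxyphenyl)-7-hydroxy-2-(4-hydroxyphenyl)-2,3-dihydro-1-benzofuran-5-yl]-6-hydroxy-2-(4-hydroxyphenyl)-2,3-dihydro-1-benzofuran-4-carbaldehyde | O=Cc1cc(O)cc2c1[C@H](c1cc(O)c3c(c1)[C@@H](c1cc(O)cc(O)c1)[C@H](c1ccc(O)cc1)O3)[C@@H](c1ccc(O)cc1)O2
F9 | step 20 | hexakis(tert-butyldimethylsilyl) ether of F8 (all six phenols silylated, same four stereocentres) | O=Cc1cc(O[Si](C)(C)C(C)(C)C)cc2c1[C@H](c1cc(O[Si](C)(C)C(C)(C)C)c3c(c1)[C@@H](c1cc(O[Si](C)(C)C(C)(C)C)cc(O[Si](C)(C)C(C)(C)C)c1)[C@H](c1ccc(O[Si](C)(C)C(C)(C)C)cc1)O3)[C@@H](c1ccc(O[Si](C)(C)C(C)(C)C)cc1)O2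
F10 | step 20 | diethyl {[4-(tert-butyldimethylsilyloxy)phenyl]methyl}phosphonate | CCOP(=O)(Cc1ccc(O[Si](C)(C)C(C)(C)C)cc1)OCC
F11 | step 20 | heptakis(tert-butyldimethylsilyl) ether of 32 (all seven phenols silylated, (E)-alkene, same four stereocentres) | CC(C)(C)[Si](C)(C)Oc1ccc(/C=C/c2cc(O[Si](C)(C)C(C)(C)C)cc3c2[C@H](c2cc(O[Si](C)(C)C(C)(C)C)c4c(c2)[C@@H](c2cc(O[Si](C)(C)C(C)(C)C)cc(O[Si](C)(C)C(C)(C)C)c2)[C@H](c2ccc(O[Si](C)(C)C(C)(C)C)cc2)O4)[C@@H](c2ccc(O[Si](C)(C)C(C)(C)C)cc2)O3)cc1
F12 | step 8 | (1S,2R)-2-[5-chloro-3-methoxy-2-(methoxymethoxy)phenyl]-2-(3,5-dimethoxyphenyl)-1-(4-methoxyphenyl)ethan-1-ol | COCOc1c(OC)cc(Cl)cc1[C@@H](c1cc(OC)cc(OC)c1)[C@@H](c1ccc(OC)cc1)O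
A1 | alternative 1 | (2R)-3-diazo-5-hydroxy-7-methoxy-2-(4-methoxyphenyl)-2,3-dihydro-4H-chromen-4-one (spatial arrangement of (2S)-naringenin) | COc1ccc(cc1)[C@H]1Oc2cc(OC)cc(O)c2C(=O)C1=[N+]=[N-]
A2 | alternative 1 | methyl (2S,3S)-4-hydroxy-6-methoxy-2-(4-methoxyphenyl)-2,3-dihydro-1-benzofuran-3-carboxylate | Oc1cc(OC)cc2c1[C@H](C(=O)OC)[C@@H](c1ccc(OC)cc1)O2
A3 | alternative 2 | (1S,2S,5E)-1-(ethynyloxy)-2-[3-methoxy-4-(methoxymethoxy)phenyl]-1,6-bis(4-methoxyphenyl)hex-5-en-3-yne | C#CO[C@H](c1ccc(OC)cc1)[C@@H](c1ccc(OCOC)c(OC)c1)C#C/C=C/c1ccc(OC)cc1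
A4 | alternative 2 | 2-ethynyl-4,4,5,5-tetramethyl-1,3,2-dioxaborolane | C#CB1OC(C)(C)C(C)(C)O1
A5 | alternative 2 | 2-[(2S,3S)-3-[3-methoxy-4-(methoxymethoxy)phenyl]-2-(4-methoxyphenyl)-4-[(E)-2-(4-methoxyphenyl)ethenyl]-2,3-dihydro-1-benzofuran-6-yl]-4,4,5,5-tetramethyl-1,3,2-dioxaborolane | COc1ccc(/C=C/c2cc(B3OC(C)(C)C(C)(C)O3)cc3c2[C@H](c2ccc(OCOC)c(OC)c2)[C@@H](c2ccc(OC)cc2)O3)cc1
A6 | alternative 3 | 4-bromo-2-[(3,5-dimethoxyphenyl)(4-methylbenzenesulfonyl)methyl]-6-methoxyphenol | COc1cc(Br)cc(C(c2cc(OC)cc(OC)c2)S(=O)(=O)c2ccc(C)cc2)c1O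
A7 | alternative 3 | 4-bromo-6-[(3,5-dimethoxyphenyl)methylidene]-2-methoxycyclohexa-2,4-dien-1-one | COC1=CC(Br)=CC(=Cc2cc(OC)cc(OC)c2)C1=O
A8 | alternative 3 | (2R,5R)-1-(4-methoxybenzyl)-2,5-dimethylthiolan-1-ium bromide | C[C@@H]1CC[C@@H](C)[S+]1Cc1ccc(OC)cc1.[Br-]
A9 | alternative 3 | (2R,3R)-5-bromo-3-(3,5-dimethoxyphenyl)-7-methoxy-2-(4-methoxyphenyl)-2,3-dihydro-1-benzofuran | Brc1cc(OC)c2c(c1)[C@@H](c1cc(OC)cc(OC)c1)[C@H](c1ccc(OC)cc1)O2
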